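**Plan**

- Target: the monoacetate of atromentin. In its quinone ring the carbonyl carbons C1 and C4 alternate with two identical two-carbon units, C2(O)–C3(aryl) and C5(O)–C6(aryl). Each unit is an aryl alkynyl ether in disguise and each carbonyl carbon is a molecule of CO.
- Retrosynthesis: remove the acetyl group and the phenol protection, cut the four ring bonds C1–C2, C3–C4, C4–C5 and C6–C1 at once, and last the aryl–alkyne bond.
- Forward: iodide 1 and ethoxyacetylene 2 are coupled to ynol ether 3. Two molecules of 3 are joined with two CO at Fe(CO)5 (4, under carbon monoxide 5) through iron complex 6 to quinone 7, the only ring-forming event.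
- Both ethoxy groups of 7 are hydrolysed (8), one of the two equivalent quinone hydroxyls is acetylated (9), and the benzyl ethers are hydrogenolysed via leuco form 10, which air reoxidises to target 11.
- Stereochemistry: the target has no stereocentre. The only selectivity to be won is the head-to-tail (2,5-diaryl) regiochemistry, decided in the ring-forming step.

Key step: step 2

Assumption: the two ring carbonyl carbons are taken from iron-bound CO that a CO atmosphere keeps in supply, and ynol ether 3 is handled cold and acid-free because it hydrates easily.

**Route**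

Step 1
Reactants: 1 1-(benzyloxy)-4-iodobenzene; 2 ethoxyacetylene (ethoxyethyne, commercial solution in hexanes)
Product: 3 1-(benzyloxy)-4-(ethoxyethynyl)benzene
Conditions: PdCl2(PPh3)2 (3 mol%), CuI (5 mol%), Et3N, THF, 0 °C → rt; filtration through Et3N-deactivated silica
Reagents that add atoms: none
Why: Sonogashira coupling, in which oxidative addition of zerovalent palladium into the aryl iodide and transmetalation from the copper acetylide of the terminal ynol ether proceed at or below room temperature, so the acid- and heat-sensitive aryl ynol ether is never warmed or exposed to acid.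

Step 2
Reactants: 3 1-(benzyloxy)-4-(ethoxyethynyl)benzene (two molecules); 4 iron pentacarbonyl, Fe(CO)5 (stoichiometric carrier and template); 5 carbon monoxide (two molecules, taken up through the carbonyl ligands on iron)
Product: 7 2,5-bis[4-(benzyloxy)phenyl]-3,6-diethoxy-1,4-benzoquinone, via tricarbonyliron quinone complex 6 (not isolated)
Conditions: Fe(CO)5 (0.6 equiv per 3), CO (1 atm), hν (365 nm), toluene, −10 °C; then FeCl3·6H2O (3 equiv), MeCN, 0 °C
Reagents that add atoms: none
Why: Proposed new method: the closest known reaction type is the photochemical Fe(CO)5-mediated [2+2+1+1] cyclocarbonylation of alkyl-, aryl- and ferrocenyl-substituted alkynes with CO to p-benzoquinones (obtained free or as tricarbonyliron complexes), which has not been shown for alkoxyalkynes. Light expels CO from zerovalent iron, ynol ether 3 binds, and two CO insertions give the maleoyl ferracycle Fe–C(=O)–C(OEt)=C(Ar)–C(=O)–Fe; a second molecule of 3 then inserts into one iron–acyl bond, and FeCl3 (oxidising zerovalent to divalent iron) releases quinone 7 from the resulting complex 6. The one ring closes by acyl–alkenyl C–C reductive elimination from the seven-membered ferracycle, so all four bonds between the two carbonyl carbons and their ring neighbours arise in this single operation and no stereocentre is formed. The step needs head-to-tail regioselectivity (2,5- rather than 2,6-diaryl): the ynol ether is polarised so that its aryl-bearing carbon is the nucleophilic terminus and iron takes the alkoxy-bearing carbon, while of the two acyl carbons of the maleoyl ferracycle the one bonded directly to C–OEt is the more electrophilic because the other is damped as a vinylogous ester, so the aryl carbon of the second alkyne should bond to the acyl carbon next to C–OEt. It also needs quinone formation to outrun [2+2+1] closure to a cyclopentadienone complex, which the CO atmosphere and the low temperature favour by keeping both acyl groups on iron until the second alkyne arrives.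

Step 3
Reactants: 7 2,5-bis[4-(benzyloxy)phenyl]-3,6-diethoxy-1,4-benzoquinone
Product: 8 2,5-bis[4-(benzyloxy)phenyl]-3,6-dihydroxy-1,4-benzoquinone
Conditions: 2 M NaOH (aq), 1,4-dioxane, 60 °C; then 1 M HCl, 0 °C
Reagents that add atoms: sodium hydroxide, [Na+].[OH-]
Why: Vinylogous ester saponification, in which hydroxide adds to each ethoxy-bearing ring carbon and expels ethoxide (addition–elimination) to give a bis-enolate that resists further attack, while the aryl benzyl ethers are inert to aqueous base.

Step 4
Reactants: 8 2,5-bis[4-(benzyloxy)phenyl]-3,6-dihydroxy-1,4-benzoquinone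
Product: 9 2,5-bis[4-(benzyloxy)phenyl]-4-hydroxy-3,6-dioxocyclohexa-1,4-dien-1-yl acetate
Conditions: Et3N (1.0 equiv), CH2Cl2, −40 °C; AcCl (1.0 equiv), −40 → 0 °C
Reagents that add atoms: acetyl chloride, CC(=O)Cl
Why: O-Acylation of a vinylogous carboxylate with an acid chloride, where the two quinone hydroxyls of 8 are equivalent so only one monoacetate exists, and one equivalent each of base and acetyl chloride at low temperature limits the second acylation, with unreacted 8 and any diacetate returned to 8 under the step 3 conditions.

Step 5
Reactants: 9 2,5-bis[4-(benzyloxy)phenyl]-4-hydroxy-3,6-dioxocyclohexa-1,4-dien-1-yl acetate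
Product: 11 4-hydroxy-2,5-bis(4-hydroxyphenyl)-3,6-dioxocyclohexa-1,4-dien-1-yl acetate (atromentin monoacetate), via leuco monoacetate 10 (not isolated)
Conditions: H2 (1 atm), 10% Pd/C, EtOAc, rt; filtration under argon; then air (O2), EtOAc, rt
Reagents that add atoms: none
Why: Hydrogenolysis of aryl benzyl ethers over Pd/C in a neutral aprotic solvent spares the ester; the quinone is reduced in passing to leuco form 10, in which acetyl shifts between neighbouring oxygens are degenerate because the four ring oxygens of the leuco core are equivalent, and this electron-rich hydroxyhydroquinone should be reoxidised by air to the p-quinone.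

**Compound list**

1 | 1-(benzyloxy)-4-iodobenzene | Ic1ccc(OCc2ccccc2)cc1 | starting material
2 | ethoxyacetylene (ethoxyethyne) | CCOC#C | starting material
3 | 1-(benzyloxy)-4-(ethoxyethynyl)benzene | CCOC#Cc1ccc(OCc2ccccc2)cc1 | intermediate
4 | iron pentacarbonyl, Fe(CO)5 | O=C=[Fe](=C=O)(=C=O)(=C=O)=C=O | starting material
5 | carbon monoxide | [C-]#[O+] | starting material
6 | tricarbonyl{η4-2,5-bis[4-(benzyloxy)phenyl]-3,6-diethoxy-1,4-benzoquinone}iron | CCOC1=C(c2ccc(OCc3ccccc3)cc2)C(=O)C(OCC)=C(c2ccc(OCc3ccccc3)cc2)C1=O.O=C=[Fe](=C=O)=C=O | intermediate
7 | 2,5-bis[4-(benzyloxy)phenyl]-3,6-diethoxy-1,4-benzoquinone | CCOC1=C(c2ccc(OCc3ccccc3)cc2)C(=O)C(OCC)=C(c2ccc(OCc3ccccc3)cc2)C1=O | intermediate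
8 | 2,5-bis[4-(benzyloxy)phenyl]-3,6-dihydroxy-1,4-benzoquinone | OC1=C(c2ccc(OCc3ccccc3)cc2)C(=O)C(O)=C(c2ccc(OCc3ccccc3)cc2)C1=O | intermediate
9 | 2,5-bis[4-(benzyloxy)phenyl]-4-hydroxy-3,6-dioxocyclohexa-1,4-dien-1-yl acetate | CC(=O)OC1=C(c2ccc(OCc3ccccc3)cc2)C(=O)C(O)=C(c2ccc(OCc3ccccc3)cc2)C1=O | intermediate
10 | 2,4,5-trihydroxy-3,6-bis(4-hydroxyphenyl)phenyl acetate (leuco monoacetate) | CC(=O)Oc1c(O)c(-c2ccc(O)cc2)c(O)c(O)c1-c1ccc(O)cc1 | intermediate
11 | 4-hydroxy-2,5-bis(4-hydroxyphenyl)-3,6-dioxocyclohexa-1,4-dien-1-yl acetate (atromentin monoacetate) | CC(=O)OC1=C(c2ccc(O)cc2)C(=O)C(O)=C(c2ccc(O)cc2)C1=O | target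

**Totals**

Total step count: 5. Longest linear sequence: 5 steps (1 and 2 → 3 → 7 → 8 → 9 → 11).

**Steps most likely to fail**

1. Step 2 (carries the label). The second ynol ether may insert without regiocontrol and give the 2,6-diaryl pattern. The ring may also close after a single CO insertion to a cyclopentadienone–iron complex, or the ynol ether may decompose under light and metal before it is captured. The fallback is known chemistry, a twofold Suzuki–Miyaura coupling on a preformed 2,5-dialkoxy-3,6-dihaloquinone, and it sets out from iodide 1. Iodine–magnesium exchange (iPrMgCl·LiCl, THF, 0 °C), then B(OMe)3 and aqueous acid, should give 4-(benzyloxy)phenylboronic acid F1. Separately, commercial bromanil (tetrabromo-1,4-benzoquinone) and NaOEt in EtOH at 0 °C should give 2,5-dibromo-3,6-diethoxy-1,4-benzoquinone F2 by twofold addition–elimination. Coupling F2 with two equivalents of F1 (PdCl2(dppf), K2CO3, dioxane, 80 °C) comes back to the route at quinone 7. The dihalide fixes the 2,5-pattern, so no regiochemical question remains.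

2. Step 4. The second acylation may compete with the first, since nothing in the substrate distinguishes them strongly, and the acetyl group may scramble between molecules during isolation. The fallback sets out from diol 8. Exhaustive acetylation (excess Ac2O, Et3N, cat. DMAP, CH2Cl2, 0 °C) should give 2,5-bis[4-(benzyloxy)phenyl]-3,6-dioxocyclohexa-1,4-diene-1,4-diyl diacetate F3. One acetate is then cleaved under controlled conditions (aqueous NaHCO3, THF, 0 °C, then dilute HCl). The first cleavage leaves a hydroxyquinone anion whose remaining acetate is a much poorer acyl donor, because its leaving group would be a dianion, so the reaction should stop at the mono stage. It comes back to the route at monoacetate 9.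

3. Step 1. The terminal ynol ether may homocouple oxidatively at copper, the amine may add to the electron-rich triple bond, or the product may hydrate during isolation. The fallback sets out from ethoxyacetylene 2. Deprotonation with n-BuLi (THF, −78 °C) and quenching with Bu3SnCl should give tributyl(ethoxyethynyl)stannane F4. A copper- and amine-free Stille coupling of F4 with iodide 1 (PdCl2(PPh3)2, Et4NCl, DMF, rt) comes back to the route at ynol ether 3.

**Further compounds**

F1 | step 2 | 4-(benzyloxy)phenylboronic acid | OB(O)c1ccc(OCc2ccccc2)cc1
F2 | step 2 | 2,5-dibromo-3,6-diethoxy-1,4-benzoquinone | CCOC1=C(Br)C(=O)C(OCC)=C(Br)C1=O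
F3 | step 4 | 2,5-bis[4-(benzyloxy)phenyl]-3,6-dioxocyclohexa-1,4-diene-1,4-diyl diacetate | CC(=O)OC1=C(c2ccc(OCc3ccccc3)cc2)C(=O)C(OC(C)=O)=C(c2ccc(OCc3ccccc3)cc2)C1=O
F4 | step 1 | tributyl(ethoxyethynyl)stannane | CCOC#C[Sn](CCCC)(CCCC)CCCC
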